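5.80% of the substrate charged is missing from Wednesday's reading at 25.0 min, and from that small gap, with Thursday's gaps and the target readings beside it, I reckon one ratio of rate constants and the top of c(target) that it gives.

| flask | substrate | reagent | remark | time |
|---|---|---|---|---|
| Thursday's | 0.15 M | 0.24 M | run made earlier |  |
| Wednesday's | 0.15 M | 0.18 M | run made earlier |  |
| eta | 0.15 M | 0.364 M |  | 40 min |
| epsilon | 0.30 M | 0.364 M |  | 40 min |
| beta | 0.60 M | 0.364 M |  | 40 min |
| zeta | 1.2 M | 0.364 M |  | 40 min |
| theta | 2.5 M | 0.364 M |  | 40 min |

- Thursday's (time / min: target / %, substrate / %): 3.00: 5.9, 92.1; 6.00: 9.8, 88.7; 10.0: 17.7, 81.1; 15.0: 24.0, 73.5; 20.0: 27.7, 67.9; 25.0: 32.0, 59.7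
- Wednesday's (time / min: target / %, substrate / %): 2.00: 3.1, 98.3; 3.00: 5.4, 95.2; 4.00: 6.0, 93.9; 6.00: 9.2, 88.6; 10.0: 12.7, 85.7; 15.0: 17.7, 80.2; 25.0: 25.9, 68.3

(readings scatter by 1 percentage point)

- a species is counted by the substrate in it: one side product B counts as two
- the earlier runs were read with a standard deviation of 1 percentage point
- steps thought possible: substrate + 2 reagent -> side product A; substrate + reagent -> target; substrate + target -> side product B
- "hardly changes" means that all values lie within two and a half points (for a concentration: within two and a half percent of the largest)

* [target] at the end for eta, epsilon, beta, zeta, theta, in this order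
* how the row runs (rises all the way / hardly changes / falls all the way / falls, then rises / rises, then falls)

I set aside the step to side product A as a small correction. Each remaining step then carries one substrate, so dividing their rates cancels c(substrate), and c(target) follows the share x of reagent left: c(target) / reagent charge = (x^S − x) / (1 − S). Here S is the selectivity factor, the rate constant of substrate + target over that of substrate + reagent. While little reagent is used, the target lost is S times the square of the used share, times the reagent charge, divided by 2. That loss is the gap divided by 2, with side product B counted as two, so the gap and the used share, read from the target reading plus half the gap, give S.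

Wednesday's gap gives 0.839, but Thursday's last gap of 8.30% gives 1.02, which is higher, so one of them cheats. Thursday's gap at 20.0 min is 4.40%, so over its last interval it grew 1.89-fold, while the square law allows 1.46-fold. A gap carries a scatter of 0.0141, so I suspect that last Thursday reading. The earlier one gives 0.787, beside Wednesday's value, and I commit to S = 0.813. In my reckoning, the rule then tops out when 33.1% of the reagent is left, at c(target) = 0.148 M. A flask above that share is still gaining target, and one below it is losing target.

The forecast gives 0.08 M, 0.128 M, 0.153 M, 0.09 M, 0.011 M, so rises, then falls: “With more substrate, reagent runs out, and the target is then eaten by excess substrate.” Its third point lies above my top.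

The flasks give 0.0843 M, 0.132 M, 0.157 M, 0.0965 M, 0.00979 M, so rises, then falls.

    substrate + 2 reagent → side product A (k = 0.00570 M⁻² min⁻¹)
    substrate + reagent → target (k = 0.0870 M⁻¹ min⁻¹)
    substrate + target → side product B (k = 0.0590 M⁻¹ min⁻¹)

Flask beta ends with 26.6% of its reagent, close to the share at the top, and the rule with my S gives 0.145 M against the 0.157 M it holds. Flask zeta, past the top with 5.65% left, gets 0.0782 M from the same rule against 0.0965 M. Flask eta still has 73.2% of its reagent at 40 min, above the share at the top, and the hour of the reading is the largest single effect on its 0.0843 M: at ten times that time, flask eta holds 0.110 M.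

(The readings stem from a simulated flask for substances that don't exist; the scatter is artificial.)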